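The readings are simulated from invented constants; the scatter is artificial.

The decision is to carry a time rather than a rate through this flask: the moment when target and side product stand level, with the ratio of target to side product reckoned outward from it to each end.

| setting | south-west | south-east | flask |
|---|---|---|---|
| starting material | 0.044 M | 0.18 M | 0.089 M |
| remark | run made earlier | run made earlier |  |
| time |  |  | 20 min |

| run | time / min | target / % | side product / % |
|---|---|---|---|
| south-west | 1.00 | 6.4 | 3.8 |
| south-west | 1.33 | 7.9 | 5.4 |
| south-west | 2.00 | 7.5 | 11.0 |
| south-west | 3.00 | 6.7 | 15.7 |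
| south-west | 5.00 | 5.1 | 25.0 |
| south-west | 8.00 | 3.9 | 35.6 |
| south-west | 12.0 | 3.2 | 45.9 |
| south-east | 1.50 | 6.9 | 6.1 |
| south-east | 3.00 | 6.3 | 15.0 |
| south-east | 5.00 | 5.6 | 25.4 |
| south-east | 6.00 | 4.5 | 29.4 |
| south-east | 8.00 | 3.9 | 34.3 |
| south-east | 10.0 | 3.6 | 41.3 |
| south-east | 12.0 | 2.4 | 46.1 |

(readings scatter by 0.5 percentage points)

- the numbers in the tables scatter with a standard deviation of 0.5 percentage points
- a reading or a percentage of target counts all its forms, free or not

- ratio of target to side product at 12 s
- ratio of target to side product at 20 min

This reckoning starts from the charge, which seems not to matter: side product at 12.0 min reads 45.9% from 0.044 M and 46.1% from 0.18 M. So the flask at 0.089 M, lying between them, can borrow both runs. Straight lines between the readings put the level point at 1.61 min in the south-west run and 1.63 min in the south-east run. The crossing time, when target equals side product, therefore reads 1.62 min.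

At 12.0 min the pooled ratio reads 0.0609. That means an exponent of 1.40 from the crossing onward: each doubling of time divides the ratio by 2.64. Run back to 12 s, this line gives 18.5; run forward to 20 min, it gives 0.0298.

The forward link is weak. From 8.00 min to 12.0 min the pooled readings show an exponent of 1.49, as read through their scatter, steeper than the line. Reforged as a steady fall of 0.152 min⁻¹, the link gives 0.0181 at 20 min. This reckoning commits to 18.5 and 0.0181.

The forecast says 10 at 12 s and 0.03 at 20 min, holding that “the kinetics look first-order”. It stands below this reckoning early and above it late.

The flask gives 20.4 at 12 s and 0.0221 at 20 min.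

    starting material → intermediate A (k = 0.440 s⁻¹)
    starting material ⇌ intermediate B (K = 3.40, k = 0.250 s⁻¹)
    intermediate B → target (k = 0.0140 s⁻¹)
    intermediate A → intermediate C (k = 0.00440 s⁻¹)
    intermediate B → intermediate D (k = 0.00240 s⁻¹)
    intermediate D → side product (k = 0.0170 s⁻¹)
    intermediate D ⇌ intermediate C (K = 5.10, k = 0.00580 s⁻¹)
    intermediate A → intermediate D (k = 0.00210 s⁻¹)
    target → over-reaction product (k = 0.00150 s⁻¹)
    starting material + target ⇌ idle adduct, settled at all times (K = 10.0 L mol⁻¹)

The forecast parts from the flask more at the early end than at the late end, and at 12 s the flask's ratio is twice the forecast's. Through the crossing time 1.62 min, the flask's ratios need an exponent of 1.44 back to 12 s and 1.52 forward to 20 min, steeper late. For a neighbouring flask charged with 0.36 M of starting material, the reckoning assumes the same crossing time and so again says 18.5 at 12 s and 0.0181 at 20 min; that neighbouring flask itself gives 20.4 and 0.0222.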